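**Strategy.** The route rests on cutting the side chain between C7′ and C8′ (numbered from the carbinol carbon C1′). This is a plain CH2–CH2 link inside the heteroatom-free C2′–C17′ polymethylene tail, remote from the fragile 4,5-dihydroxycyclopent-2-enone ring. Because no functionality must remain there, a Pd–NHC-catalysed alkyl–alkyl Negishi coupling attaches the whole decyl unit to a primary bromide in one traceless operation, with all three stereocentres already in place. Its precursor is the C7 bromide made by one stereocentre-regenerating aldol of the (3aS,6aS) acetonide of cis-4,5-dihydroxycyclopent-2-enone with 7-bromoheptanal; aqueous acid then releases the triol.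

Key step: step 2

Assumption: enone 1 (the (+)-(3aS,6aS) enantiomer), 7-bromoheptanal 2 and decylzinc bromide 6 (0.5 M in THF) are taken as catalogue compounds.

Remark: the C3a descriptor is S in 1 and 4 and R in 5 and 7 only because O–Si outranks O–C in the CIP rules; the spatial arrangement is the same throughout.

Step 1
Reactants: 1 (3aS,6aS)-2,2-dimethyl-3a,6a-dihydro-4H-cyclopenta[d][1,3]dioxol-4-one; 2 7-bromoheptanal
Product: 5 (3aR,6aS)-3a-[(1S)-7-bromo-1-(trimethylsilyloxy)heptyl]-2,2-dimethyl-3a,6a-dihydro-4H-cyclopenta[d][1,3]dioxol-4-one, via lithium dienolate 3 (not isolated), via lithium aldolate 4 (not isolated)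
Conditions: LDA (1.05 equiv), THF, −78 °C; then 2 (1.2 equiv), −78 °C; then TMSCl (1.5 equiv), −78 → −30 °C; pH 7 buffer
Reagents that add atoms: chlorotrimethylsilane (TMSCl), C[Si](C)(C)Cl
Why: Kinetic α′-deprotonation should give the cross-conjugated lithium dienolate, which adds to the aldehyde in a lithium enolate aldol addition: the aldehyde must enter anti to the C6a–O bond because only the cis-fused dioxolane can re-form (this sets C3a by self-regeneration of the stereocentre), a Zimmerman–Traxler chair with the alkyl chain equatorial and the enolate oxygen substituent O3 pseudo-axial should place O3 and the new carbinol oxygen syn, i.e. (1S), and TMSCl caps the aldolate before retro-aldol can set in.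

Step 2
Reactants: 5 (3aR,6aS)-3a-[(1S)-7-bromo-1-(trimethylsilyloxy)heptyl]-2,2-dimethyl-3a,6a-dihydro-4H-cyclopenta[d][1,3]dioxol-4-one; 6 decylzinc bromide
Product: 7 (3aR,6aS)-2,2-dimethyl-3a-[(1S)-1-(trimethylsilyloxy)heptadecyl]-3a,6a-dihydro-4H-cyclopenta[d][1,3]dioxol-4-one
Conditions: 6 (1.6 equiv, 0.5 M in THF), Pd-PEPPSI-IPr (2 mol%), LiBr (3 equiv), THF/NMP (2:1), rt
Reagents that add atoms: none
Why: The Pd(0)–NHC species released from the precatalyst should insert into the primary C7′–Br bond of 5 by SN2-type oxidative addition, the decyl group is transferred from the bromide-activated zincate, and the bulky IPr ligand drives C(sp3)–C(sp3) reductive elimination ahead of β-hydride elimination, so the C7′–C8′ bond forms directly at the alkane oxidation level. The closest known reaction type is the Pd–NHC-catalysed alkyl–alkyl Negishi coupling of unactivated primary alkyl bromides with alkylzinc halides at room temperature. No ring is closed and no stereocentre is created or touched, since the three existing ones lie six or more bonds from the reacting carbon. The selectivity needed is chemoselectivity for the C–Br bond over the cyclopentenone, which should be secured because alkylzinc halides do not add 1,2 or 1,4 to enones without copper, nickel or silyl activation, as Pd-catalysed Negishi couplings of halocyclopentenones show. The neutral, base-free medium should leave the acetonide, the TMS ether and the retro-aldol-prone C3a–C1′ bond intact, and the TMS cap removes the only acidic proton that could quench the zinc reagent.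

Step 3
Reactants: 7 (3aR,6aS)-2,2-dimethyl-3a-[(1S)-1-(trimethylsilyloxy)heptadecyl]-3a,6a-dihydro-4H-cyclopenta[d][1,3]dioxol-4-one
Product: 8 (4S,5S)-4,5-dihydroxy-5-[(1S)-1-hydroxyheptadecyl]cyclopent-2-en-1-one
Conditions: TFA/H2O (4:1), THF co-solvent, 0 °C → rt
Reagents that add atoms: none
Why: Acid-catalysed silyl ether solvolysis and acetal hydrolysis (via the oxocarbenium ion at the CMe2 carbon) should free the three hydroxyls with all C–O bonds of the stereocentres retained, since C5 is quaternary and can neither enolise nor eliminate and neither carbinol ionises next to the electron-poor enone.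

**Compound list**

1 | (3aS,6aS)-2,2-dimethyl-3a,6a-dihydro-4H-cyclopenta[d][1,3]dioxol-4-one | CC1(C)O[C@H]2C=CC(=O)[C@H]2O1 | starting material
2 | 7-bromoheptanal | O=CCCCCCCBr | starting material
3 | lithium (6aS)-2,2-dimethyl-6aH-cyclopenta[d][1,3]dioxol-4-olate (lithium dienolate of 1) | [Li]OC1=C2OC(C)(C)O[C@H]2C=C1 | intermediate
4 | lithium (1S)-7-bromo-1-[(3aS,6aS)-2,2-dimethyl-4-oxo-3a,6a-dihydro-4H-cyclopenta[d][1,3]dioxol-3a-yl]heptan-1-olate (lithium aldolate) | BrCCCCCC[C@H](O[Li])[C@@]1(OC(C)(C)O2)C(=O)C=C[C@@H]12 | intermediate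
5 | (3aR,6aS)-3a-[(1S)-7-bromo-1-(trimethylsilyloxy)heptyl]-2,2-dimethyl-3a,6a-dihydro-4H-cyclopenta[d][1,3]dioxol-4-one | BrCCCCCC[C@H](O[Si](C)(C)C)[C@@]1(OC(C)(C)O2)C(=O)C=C[C@@H]12 | intermediate
6 | decylzinc bromide | CCCCCCCCCC[Zn]Br | starting material
7 | (3aR,6aS)-2,2-dimethyl-3a-[(1S)-1-(trimethylsilyloxy)heptadecyl]-3a,6a-dihydro-4H-cyclopenta[d][1,3]dioxol-4-one | CCCCCCCCCCCCCCCC[C@H](O[Si](C)(C)C)[C@@]1(OC(C)(C)O2)C(=O)C=C[C@@H]12 | intermediate
8 | (4S,5S)-4,5-dihydroxy-5-[(1S)-1-hydroxyheptadecyl]cyclopent-2-en-1-one | CCCCCCCCCCCCCCCC[C@H](O)[C@@]1(O)C(=O)C=C[C@@H]1O | target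

**Totals.** Total step count: 3. Longest linear sequence: 3 steps (1 → 5 → 7 → 8).

**Steps most likely to fail**

Step 2 (key step). The organozinc may be consumed by conjugate addition to the enone, the alkylpalladium intermediate may undergo β-hydride elimination or reduction, and the enone may bind Pd(0) so that oxidative addition stalls. The fallback makes the C7′–C8′ bond before the ring is attached. It sets out from 2: acetalisation (ethylene glycol, p-TsOH, toluene, Dean–Stark) should give 2-(6-bromohexyl)-1,3-dioxolane F1. A copper-catalysed Kochi alkyl–alkyl coupling with decylmagnesium bromide (Li2CuCl4 cat., THF, −10 °C → rt) should give 2-hexadecyl-1,3-dioxolane F2, and aqueous HCl/THF should release heptadecanal F3. F3 then takes the place of 2 in the step 1 protocol (enolate 3, then TMSCl) and should give, through the lithium aldolate F4, compound 7, where the route is rejoined.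

Step 1. A loose lithium transition state may give poor facial selectivity at the aldehyde carbon, and the free dienolate or aldolate may suffer β-elimination of the C6a alkoxide or retro-aldol equilibration before silylation. The fallback is a boron-mediated aldol that never forms a free enolate. It sets out from 1: soft enolisation (c-Hex2BCl, Et3N, Et2O, −78 → 0 °C) should give the dicyclohexylboron dienolate F5. Addition of 2 at −78 °C should give the boron aldolate F6 through a tighter chair with short B–O bonds, with the same sense of induction. Hydrolytic work-up (MeOH/pH 7 buffer) should give (3aS,6aS)-3a-[(1S)-7-bromo-1-hydroxyheptyl]-2,2-dimethyl-3a,6a-dihydro-4H-cyclopenta[d][1,3]dioxol-4-one F7. Silylation (TMSCl, imidazole, CH2Cl2) returns to the route at 5.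

Step 3. Hydrolysis of the hindered dioxolane may be slow on the waxy C17 substrate, so that long acid contact promotes retro-aldol cleavage of the C5–C1′ bond or other degradation of the liberated ketol. The fallback re-orders the end game so that the last step needs no strong acid. It sets out from 5: the same aqueous TFA treatment on the short-chain, more polar bromide should give (4S,5S)-5-[(1S)-7-bromo-1-hydroxyheptyl]-4,5-dihydroxycyclopent-2-en-1-one F8. N-(Trimethylsilyl)imidazole (CH2Cl2, rt) should give (4S,5S)-5-[(1S)-7-bromo-1-(trimethylsilyloxy)heptyl]-4,5-bis(trimethylsilyloxy)cyclopent-2-en-1-one F9. Negishi coupling with 6 under the step 2 conditions should give (4S,5S)-4,5-bis(trimethylsilyloxy)-5-[(1S)-1-(trimethylsilyloxy)heptadecyl]cyclopent-2-en-1-one F10. AcOH/THF/H2O at rt should then remove the three TMS groups and return to the route at 8.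

**Further compounds**

F1 | step 2 | 2-(6-bromohexyl)-1,3-dioxolane | BrCCCCCCC1OCCO1
F2 | step 2 | 2-hexadecyl-1,3-dioxolane | CCCCCCCCCCCCCCCCC1OCCO1
F3 | step 2 | heptadecanal | CCCCCCCCCCCCCCCCC=O
F4 | step 2 | lithium (1S)-1-[(3aS,6aS)-2,2-dimethyl-4-oxo-3a,6a-dihydro-4H-cyclopenta[d][1,3]dioxol-3a-yl]heptadecan-1-olate | CCCCCCCCCCCCCCCC[C@H](O[Li])[C@@]1(OC(C)(C)O2)C(=O)C=C[C@@H]12
F5 | step 1 | dicyclohexyl{[(6aS)-2,2-dimethyl-6aH-cyclopenta[d][1,3]dioxol-4-yl]oxy}borane (boron dienolate of 1) | C1CCCCC1B(C1CCCCC1)OC1=C2OC(C)(C)O[C@H]2C=C1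
F6 | step 1 | (3aS,6aS)-3a-[(1S)-7-bromo-1-(dicyclohexylboranyloxy)heptyl]-2,2-dimethyl-3a,6a-dihydro-4H-cyclopenta[d][1,3]dioxol-4-one (boron aldolate) | BrCCCCCC[C@H](OB(C1CCCCC1)C1CCCCC1)[C@@]1(OC(C)(C)O2)C(=O)C=C[C@@H]12
F7 | step 1 | (3aS,6aS)-3a-[(1S)-7-bromo-1-hydroxyheptyl]-2,2-dimethyl-3a,6a-dihydro-4H-cyclopenta[d][1,3]dioxol-4-one | BrCCCCCC[C@H](O)[C@@]1(OC(C)(C)O2)C(=O)C=C[C@@H]12
F8 | step 3 | (4S,5S)-5-[(1S)-7-bromo-1-hydroxyheptyl]-4,5-dihydroxycyclopent-2-en-1-one | BrCCCCCC[C@H](O)[C@@]1(O)C(=O)C=C[C@@H]1O
F9 | step 3 | (4S,5S)-5-[(1S)-7-bromo-1-(trimethylsilyloxy)heptyl]-4,5-bis(trimethylsilyloxy)cyclopent-2-en-1-one | BrCCCCCC[C@H](O[Si](C)(C)C)[C@@]1(O[Si](C)(C)C)C(=O)C=C[C@@H]1O[Si](C)(C)C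
F10 | step 3 | (4S,5S)-4,5-bis(trimethylsilyloxy)-5-[(1S)-1-(trimethylsilyloxy)heptadecyl]cyclopent-2-en-1-one | CCCCCCCCCCCCCCCC[C@H](O[Si](C)(C)C)[C@@]1(O[Si](C)(C)C)C(=O)C=C[C@@H]1O[Si](C)(C)C
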